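**Retrosynthetic overview**

1. Skeleton numbering: C1 methyl-bearing fusion carbon, C2/C3 ring CH2, C4 = C(OH)(i-Pr), C5 fusion CH, C6 = CH–O2CAr, C7 CH2, C8(CH3)–C9 epoxide, C10 CH2. The five-membered ring is C1–C5; the seven-membered ring is C1, C5–C10.
2. Target ⇐ phenol desilylation ⇐ α-face epoxidation of C8=C9 (oxirane, formed last) ⇐ C6–O acylation with silyl-protected 4-hydroxybenzoic acid ⇐ 4,6-diol ⇐ C6 ketone.
3. Seven-membered ring (formed second): C6–C7 bond by rhodium hydroacylation of a C6 aldehyde onto the C10=C9–C8(CH3)=C7 diene on C1. The C4 carbinol comes from isopropyl addition anti to the C5 substituent.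
4. Five-membered ring (formed first), the feature the plan rests on: ring C1–C5 read as a cyclopent-2-enone (C4=O flanked by C3 and C5, C2=C3, quaternary C1 next to C5). Its C5–C1 bond is made by gold Rautenstrauch rearrangement, alkyne carbon C5 (carrying C6 as diethyl acetal) meeting the trisubstituted alkene terminus C1 (CH3, CH2OTBS) with C3→C1 chirality transfer.
5. (S)-Pivalate ⇐ (S)-propargylic alcohol ⇐ ynone ⇐ lithiated 3,3-diethoxyprop-1-yne + (E)-4-silyloxy-3-methylbut-2-enal ⇐ prenyl acetate.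

Key step: step 9

Remark: locants C1–C10 are the skeleton numbers above; prenyl acetate (the commercial acetate of 3-methylbut-2-en-1-ol) is taken as starting material; TBS = tert-butyldimethylsilyl, TES = triethylsilyl.

**Route**

Step 1
Reactants: 1 3-methylbut-2-en-1-yl acetate
Product: 3 (E)-4-hydroxy-3-methylbut-2-en-1-yl acetate, via enal acetate 2 (not isolated)
Conditions: SeO2 (0.5 equiv), t-BuOOH (2 equiv), salicylic acid (0.1 equiv), CH2Cl2, rt; then NaBH4, MeOH, 0 °C
Reagents that add atoms: tert-butyl hydroperoxide CC(C)(C)OO (oxygen, relayed by selenium dioxide O=[Se]=O)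
Why: SeO2 allylic oxidation (ene reaction then [2,3]-shift) takes the methyl group trans to the acetoxymethyl chain, so the new CH2OH is (E), and borohydride returns over-oxidised enal 2 to the alcohol.

Step 2
Reactants: 3 (E)-4-hydroxy-3-methylbut-2-en-1-yl acetate
Product: 4 (E)-4-{[tert-butyl(dimethyl)silyl]oxy}-3-methylbut-2-en-1-yl acetate
Conditions: TBSCl, imidazole, DMF, 0 °C to rt
Reagents that add atoms: tert-butyldimethylsilyl chloride CC(C)(C)[Si](C)(C)Cl
Why: Imidazole-promoted silylation of the primary allylic alcohol, with no effect on the ester or the alkene geometry.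

Step 3
Reactants: 4 (E)-4-{[tert-butyl(dimethyl)silyl]oxy}-3-methylbut-2-en-1-yl acetate
Product: 5 (E)-4-{[tert-butyl(dimethyl)silyl]oxy}-3-methylbut-2-en-1-ol
Conditions: K2CO3, MeOH, 0 °C
Reagents that add atoms: none
Why: Base-catalysed transesterification removes the acetate while the silyl ether is stable to carbonate in methanol.

Step 4
Reactants: 5 (E)-4-{[tert-butyl(dimethyl)silyl]oxy}-3-methylbut-2-en-1-ol
Product: 6 (E)-4-{[tert-butyl(dimethyl)silyl]oxy}-3-methylbut-2-enal
Conditions: MnO2, CH2Cl2, rt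
Reagents that add atoms: none
Why: MnO2 oxidation of an allylic alcohol stops at the enal and leaves the (E)-geometry (CHO trans to CH2OTBS) untouched.

Step 5
Reactants: 7 3,3-diethoxyprop-1-yne; 6 (E)-4-{[tert-butyl(dimethyl)silyl]oxy}-3-methylbut-2-enal
Product: 9 racemic (E)-7-{[tert-butyl(dimethyl)silyl]oxy}-1,1-diethoxy-6-methylhept-5-en-2-yn-4-ol, via lithium acetylide 8 (not isolated)
Conditions: n-BuLi, THF, −78 °C; then 6; H2O
Reagents that add atoms: none
Why: Lithium acetylide 1,2-addition to the enal is fast at −78 °C and gives the C3 carbinol (racemic at this stage) carrying both the alkyne and the alkene.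

Step 6
Reactants: 9 racemic (E)-7-{[tert-butyl(dimethyl)silyl]oxy}-1,1-diethoxy-6-methylhept-5-en-2-yn-4-ol
Product: 10 (E)-7-{[tert-butyl(dimethyl)silyl]oxy}-1,1-diethoxy-6-methylhept-5-en-2-yn-4-one
Conditions: MnO2, CH2Cl2, rt
Reagents that add atoms: none
Why: MnO2 oxidation of the doubly activated (allylic and propargylic) carbinol gives the cross-conjugated ynone without touching acetal or silyl ether.

Step 7
Reactants: 10 (E)-7-{[tert-butyl(dimethyl)silyl]oxy}-1,1-diethoxy-6-methylhept-5-en-2-yn-4-one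
Product: 11 (4S,5E)-7-{[tert-butyl(dimethyl)silyl]oxy}-1,1-diethoxy-6-methylhept-5-en-2-yn-4-ol
Conditions: (S)-1-methyl-3,3-diphenyltetrahydro-1H,3H-pyrrolo[1,2-c][1,3,2]oxazaborole [(S)-Me-CBS, 20 mol%], BH3·SMe2, THF, −40 °C; MeOH quench
Reagents that add atoms: none
Why: In this Corey–Bakshi–Shibata reduction the bent β,β-disubstituted alkenyl group should act as the large and the linear alkynyl group as the small substituent, so the (S)-catalyst should give the (S)-carbinol at C3 (to be confirmed by Mosher ester analysis of 11, the (R)-catalyst serving otherwise).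

Step 8
Reactants: 11 (4S,5E)-7-{[tert-butyl(dimethyl)silyl]oxy}-1,1-diethoxy-6-methylhept-5-en-2-yn-4-ol
Product: 12 (4S,5E)-7-{[tert-butyl(dimethyl)silyl]oxy}-1,1-diethoxy-6-methylhept-5-en-2-yn-4-yl 2,2-dimethylpropanoate
Conditions: pivaloyl chloride, Et3N, 4-(dimethylamino)pyridine (10 mol%), CH2Cl2, 0 °C to rt
Reagents that add atoms: pivaloyl chloride CC(C)(C)C(=O)Cl
Why: Nucleophile-catalysed O-acylation takes place at oxygen only, so the C3 configuration is retained.

Step 9
Reactants: 12 (4S,5E)-7-{[tert-butyl(dimethyl)silyl]oxy}-1,1-diethoxy-6-methylhept-5-en-2-yn-4-yl 2,2-dimethylpropanoate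
Product: 14 (4S,5S)-4-({[tert-butyl(dimethyl)silyl]oxy}methyl)-5-(diethoxymethyl)-4-methylcyclopent-2-en-1-one, via dienyl pivalate 13 (not isolated)
Conditions: Ph3PAuCl (5 mol%), AgSbF6 (5 mol%), MeCN containing H2O (2 equiv), −20 °C to rt
Reagents that add atoms: none
Why: Ph3PAu+ (monovalent gold) binds the C4≡C5 alkyne, the pivalate carbonyl oxygen attacks C4 (1,2-acyloxy shift through a dioxolenium ion, the σ-withdrawing acetal on C5 directing attack to the remote alkyne carbon and disfavouring the 1,3-shift), and ionisation of C3–O leaves an aurated pentadienyl cation that closes between C5 and C1; loss of gold gives dienyl pivalate 13, which the water present hydrolyses to the C4 ketone. The closest known reaction is the gold-catalysed Rautenstrauch rearrangement of 1-ethynyl-2-propenyl pivalates to cyclopent-2-enones. The five-membered ring is closed by a five-centre, 4π (Nazarov-like) cyclisation of the C5–C4–C3–C2–C1 unit, both termini ending in the ring. C1 is controlled by the C3 stereocentre: the C3–O bond leaves perpendicular to the C1=C2 plane, C5 bonds to the opposite face of C1 before the helical cation can invert, and the (E)-alkene puts CH3 inside and CH2OTBS outside, which should turn (S)-C3 into (S)-C1 of 14 (the C1 configuration of the target); C5 is set only by protonation and is adjusted in step 10. The step needs the 1,2-shift to beat the 1,3-shift and ring closure to beat racemisation of the cation, which the acetal polarisation, the electron-rich trisubstituted alkene terminus and the low temperature should secure, while quaternary C1 keeps the C2=C3 bond from migrating.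

Step 10
Reactants: 14 (4S,5S)-4-({[tert-butyl(dimethyl)silyl]oxy}methyl)-5-(diethoxymethyl)-4-methylcyclopent-2-en-1-one
Product: 15 (2S,3S)-3-({[tert-butyl(dimethyl)silyl]oxy}methyl)-2-(diethoxymethyl)-3-methylcyclopentan-1-one
Conditions: H2 (1 atm), 5% Pd/C, EtOAc, rt; then K2CO3, MeOH, rt
Reagents that add atoms: none
Why: Heterogeneous hydrogenation saturates the disubstituted enone C2=C3 bond, and base then equilibrates C5 through the enolate towards the epimer with the acetal trans to the CH2OTBS arm (cis to CH3); this steric bias is probably modest, so the epimers are separated and the minor one is returned to the base.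

Step 11
Reactants: 15 (2S,3S)-3-({[tert-butyl(dimethyl)silyl]oxy}methyl)-2-(diethoxymethyl)-3-methylcyclopentan-1-one
Product: 16 (1R,2R,3S)-3-({[tert-butyl(dimethyl)silyl]oxy}methyl)-2-(diethoxymethyl)-3-methyl-1-(propan-2-yl)cyclopentan-1-ol
Conditions: i-PrMgCl (3 equiv), anhydrous CeCl3 (3 equiv), THF, −78 to 0 °C
Reagents that add atoms: isopropylmagnesium chloride CC(C)[Mg]Cl
Why: Organocerium 1,2-addition suppresses enolisation of the hindered β-keto acetal, and attack on C4 from the face opposite the adjacent C5 acetal and the pseudoaxial C1 methyl should place OH cis to C6 and isopropyl trans, which is (R) at C4.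

Step 12
Reactants: 16 (1R,2R,3S)-3-({[tert-butyl(dimethyl)silyl]oxy}methyl)-2-(diethoxymethyl)-3-methyl-1-(propan-2-yl)cyclopentan-1-ol
Product: 17 (1R,2R,3S)-2-(diethoxymethyl)-3-(hydroxymethyl)-3-methyl-1-(propan-2-yl)cyclopentan-1-ol
Conditions: n-Bu4NF, THF, rt
Reagents that add atoms: none
Why: Fluoride desilylation frees the C10 alcohol under basic conditions that leave the acetal intact.

Step 13
Reactants: 17 (1R,2R,3S)-2-(diethoxymethyl)-3-(hydroxymethyl)-3-methyl-1-(propan-2-yl)cyclopentan-1-ol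
Product: 18 (1S,2R,3R)-2-(diethoxymethyl)-3-hydroxy-1-methyl-3-(propan-2-yl)cyclopentane-1-carbaldehyde
Conditions: Dess–Martin periodinane, NaHCO3, CH2Cl2, 0 °C to rt
Reagents that add atoms: none
Why: Buffered Dess–Martin oxidation converts the primary alcohol into the non-enolisable C10 aldehyde while the tertiary alcohol cannot be oxidised and the trans C4–OH cannot form a lactol with C10.

Step 14
Reactants: 18 (1S,2R,3R)-2-(diethoxymethyl)-3-hydroxy-1-methyl-3-(propan-2-yl)cyclopentane-1-carbaldehyde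
Product: 19 (3E)-4-[(1R,2R,3R)-2-(diethoxymethyl)-3-hydroxy-1-methyl-3-(propan-2-yl)cyclopentyl]but-3-en-2-one
Conditions: dimethyl (2-oxopropyl)phosphonate, LiCl, i-Pr2NEt, MeCN, rt
Reagents that add atoms: dimethyl (2-oxopropyl)phosphonate CC(=O)CP(=O)(OC)OC
Why: Horner–Wadsworth–Emmons olefination under mild lithium chloride–amine conditions adds C9, C8, C7 and the C8 methyl and gives the (E)-enone with the stabilised phosphonate.

Step 15
Reactants: 19 (3E)-4-[(1R,2R,3R)-2-(diethoxymethyl)-3-hydroxy-1-methyl-3-(propan-2-yl)cyclopentyl]but-3-en-2-one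
Product: 20 (1R,2R,3R)-2-(diethoxymethyl)-3-methyl-3-[(1E)-3-methylbuta-1,3-dien-1-yl]-1-(propan-2-yl)cyclopentan-1-ol
Conditions: Ph3PCH3Br (4 equiv), KOt-Bu (3.8 equiv), THF, 0 °C to rt
Reagents that add atoms: methyltriphenylphosphonium bromide C[P+](c1ccccc1)(c1ccccc1)c1ccccc1.[Br-]
Why: Wittig methylenation of the enone carbonyl (1,2-attack by the unstabilised ylide, excess reagent covering the free hydroxyl) gives the 2-methyl-1,3-diene with the C9=C10 geometry unchanged.

Step 16
Reactants: 20 (1R,2R,3R)-2-(diethoxymethyl)-3-methyl-3-[(1E)-3-methylbuta-1,3-dien-1-yl]-1-(propan-2-yl)cyclopentan-1-ol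
Product: 22 (1R,2R,5R)-2-methyl-2-[(1E)-3-methylbuta-1,3-dien-1-yl]-5-(propan-2-yl)-5-[(triethylsilyl)oxy]cyclopentane-1-carbaldehyde, via lutidinium triflate 21 (not isolated)
Conditions: TESOTf (3 equiv), 2,6-lutidine (4 equiv), CH2Cl2, 0 °C; then H2O, rt
Reagents that add atoms: triethylsilyl trifluoromethanesulfonate CC[Si](CC)(CC)OS(=O)(=O)C(F)(F)F; water O
Why: The silyl triflate–2,6-lutidine pair silylates the tertiary C4 hydroxyl and converts the diethyl acetal through pyridinium salt 21 into the aldehyde on aqueous work-up without free acid that could harm the diene, and at epimerisable C5 the isomer with CHO trans to the isopropyl group is also the stable one.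

Step 17
Reactants: 22 (1R,2R,5R)-2-methyl-2-[(1E)-3-methylbuta-1,3-dien-1-yl]-5-(propan-2-yl)-5-[(triethylsilyl)oxy]cyclopentane-1-carbaldehyde
Product: 23 (3R,3aR,8aR)-6,8a-dimethyl-3-(propan-2-yl)-3-[(triethylsilyl)oxy]-2,3,3a,5,8,8a-hexahydroazulen-4(1H)-one
Conditions: [Rh(dppe)]ClO4 (10 mol%, dppe = Ph2PCH2CH2PPh2, from [Rh(nbd)(dppe)]ClO4 and H2), ClCH2CH2Cl, 65 °C
Reagents that add atoms: none
Why: In this intramolecular hydroacylation of a 4,6-dienal with cationic monovalent rhodium, C6–H oxidative addition, hydride transfer to C10 and reductive elimination at C7 of the acyl π-allyl complex (after syn to anti isomerisation) close the seven-membered ring with the double bond at C8=C9, the trans C5/C1 arms becoming the trans ring fusion with no stereocentre made or touched.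

Step 18
Reactants: 23 (3R,3aR,8aR)-6,8a-dimethyl-3-(propan-2-yl)-3-[(triethylsilyl)oxy]-2,3,3a,5,8,8a-hexahydroazulen-4(1H)-one
Product: 25 (3R,3aS,4R,8aR)-6,8a-dimethyl-3-(propan-2-yl)-1,2,3,3a,4,5,8,8a-octahydroazulene-3,4-diol, via silyl ether alcohol 24 (not isolated)
Conditions: LiBH(s-Bu)3, THF, −78 °C; then H2O, n-Bu4NF, rt
Reagents that add atoms: none
Why: The bulky hydride should attack the C6 ketone equatorially from the α-face (that of H5), away from the axial C1 methyl and the C4 silyloxy group on the β-face, giving the β (R) alcohol cis to the C1 methyl as in trialkylborohydride reductions of 2-alkylcycloalkanones to cis alcohols, and fluoride then removes the triethylsilyl group in the same flask.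

Step 19
Reactants: 26 4-hydroxybenzoic acid
Product: 28 4-{[tert-butyl(dimethyl)silyl]oxy}benzoic acid, via silyl ester 27 (not isolated)
Conditions: TBSCl (2.5 equiv), imidazole, DMF, rt; then K2CO3, THF/MeOH/H2O, rt; citric acid
Reagents that add atoms: tert-butyldimethylsilyl chloride CC(C)(C)[Si](C)(C)Cl
Why: Double silylation followed by selective hydrolysis of the far more labile silyl ester leaves the aryl silyl ether and the free acid.

Step 20
Reactants: 25 (3R,3aS,4R,8aR)-6,8a-dimethyl-3-(propan-2-yl)-1,2,3,3a,4,5,8,8a-octahydroazulene-3,4-diol; 28 4-{[tert-butyl(dimethyl)silyl]oxy}benzoic acid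
Product: 29 (3R,3aS,4R,8aR)-3-hydroxy-6,8a-dimethyl-3-(propan-2-yl)-1,2,3,3a,4,5,8,8a-octahydroazulen-4-yl 4-{[tert-butyl(dimethyl)silyl]oxy}benzoate
Conditions: N,N'-dicyclohexylcarbodiimide, 4-(dimethylamino)pyridine (20 mol%), CH2Cl2, rt
Reagents that add atoms: none
Why: Steglich esterification acylates the secondary C6 hydroxyl with retention while the tertiary C4 hydroxyl is too hindered to react.

Step 21
Reactants: 29 (3R,3aS,4R,8aR)-3-hydroxy-6,8a-dimethyl-3-(propan-2-yl)-1,2,3,3a,4,5,8,8a-octahydroazulen-4-yl 4-{[tert-butyl(dimethyl)silyl]oxy}benzoate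
Product: 30 (8R,9S)-8,9-epoxide of 29 (oxirane oxygen on the face opposite the C1 methyl and the C6 ester)
Conditions: m-CPBA, NaHCO3, CH2Cl2, 0 °C
Reagents that add atoms: 3-chloroperoxybenzoic acid OOC(=O)c1cccc(Cl)c1
Why: Prilezhaev epoxidation of the only alkene should occur on the α-face of C8=C9 because the β-face is screened by the axial C1 methyl and the C6 aroyloxy group, which sets (8R,9S), and the bicarbonate buffer prevents acid-induced opening by the C4 hydroxyl.

Step 22
Reactants: 30 (8R,9S)-8,9-epoxide of 29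
Product: 31 target CNP0163817.3, (1R,4R,5S,6R,8R,9S)-8,9-epoxy-4-hydroxy ester of 4-hydroxybenzoic acid in the skeleton numbering
Conditions: n-Bu4NF, AcOH, THF, 0 °C
Reagents that add atoms: none
Why: Fluoride cleaves the aryl silyl ether within minutes, and the acetic acid buffer protects the epoxide, the benzoate and the tertiary alcohol.

**Compound list**

1 | 3-methylbut-2-en-1-yl acetate | CC(C)=CCOC(C)=O | starting material
2 | (E)-3-methyl-4-oxobut-2-en-1-yl acetate | CC(=O)OC/C=C(\C)C=O | intermediate (not isolated)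
3 | (E)-4-hydroxy-3-methylbut-2-en-1-yl acetate | CC(=O)OC/C=C(\C)CO | intermediate
4 | (E)-4-{[tert-butyl(dimethyl)silyl]oxy}-3-methylbut-2-en-1-yl acetate | CC(=O)OC/C=C(\C)CO[Si](C)(C)C(C)(C)C | intermediate
5 | (E)-4-{[tert-butyl(dimethyl)silyl]oxy}-3-methylbut-2-en-1-ol | OC/C=C(\C)CO[Si](C)(C)C(C)(C)C | intermediate
6 | (E)-4-{[tert-butyl(dimethyl)silyl]oxy}-3-methylbut-2-enal | O=C/C=C(\C)CO[Si](C)(C)C(C)(C)C | intermediate
7 | 3,3-diethoxyprop-1-yne | C#CC(OCC)OCC | starting material
8 | lithium 3,3-diethoxyprop-1-yn-1-ide | [Li]C#CC(OCC)OCC | intermediate (not isolated)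
9 | racemic (E)-7-{[tert-butyl(dimethyl)silyl]oxy}-1,1-diethoxy-6-methylhept-5-en-2-yn-4-ol | CCOC(OCC)C#CC(O)/C=C(\C)CO[Si](C)(C)C(C)(C)C | intermediate
10 | (E)-7-{[tert-butyl(dimethyl)silyl]oxy}-1,1-diethoxy-6-methylhept-5-en-2-yn-4-one | CCOC(OCC)C#CC(=O)/C=C(\C)CO[Si](C)(C)C(C)(C)C | intermediate
11 | (4S,5E)-7-{[tert-butyl(dimethyl)silyl]oxy}-1,1-diethoxy-6-methylhept-5-en-2-yn-4-ol | CCOC(OCC)C#C[C@@H](O)/C=C(\C)CO[Si](C)(C)C(C)(C)C | intermediate
12 | (4S,5E)-7-{[tert-butyl(dimethyl)silyl]oxy}-1,1-diethoxy-6-methylhept-5-en-2-yn-4-yl 2,2-dimethylpropanoate | CCOC(OCC)C#C[C@@H](OC(=O)C(C)(C)C)/C=C(\C)CO[Si](C)(C)C(C)(C)C | intermediate (key-step precursor)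
13 | (3S)-3-({[tert-butyl(dimethyl)silyl]oxy}methyl)-2-(diethoxymethyl)-3-methylcyclopenta-1,4-dien-1-yl 2,2-dimethylpropanoate | CCOC(OCC)C1=C(OC(=O)C(C)(C)C)C=C[C@]1(C)CO[Si](C)(C)C(C)(C)C | intermediate (not isolated)
14 | (4S,5S)-4-({[tert-butyl(dimethyl)silyl]oxy}methyl)-5-(diethoxymethyl)-4-methylcyclopent-2-en-1-one | O=C1C=C[C@](C)(CO[Si](C)(C)C(C)(C)C)[C@H]1C(OCC)OCC | intermediate (key-step product)
15 | (2S,3S)-3-({[tert-butyl(dimethyl)silyl]oxy}methyl)-2-(diethoxymethyl)-3-methylcyclopentan-1-one | O=C1CC[C@](C)(CO[Si](C)(C)C(C)(C)C)[C@H]1C(OCC)OCC | intermediate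
16 | (1R,2R,3S)-3-({[tert-butyl(dimethyl)silyl]oxy}methyl)-2-(diethoxymethyl)-3-methyl-1-(propan-2-yl)cyclopentan-1-ol | CC(C)[C@]1(O)CC[C@](C)(CO[Si](C)(C)C(C)(C)C)[C@H]1C(OCC)OCC | intermediate
17 | (1R,2R,3S)-2-(diethoxymethyl)-3-(hydroxymethyl)-3-methyl-1-(propan-2-yl)cyclopentan-1-ol | CC(C)[C@]1(O)CC[C@](C)(CO)[C@H]1C(OCC)OCC | intermediate
18 | (1S,2R,3R)-2-(diethoxymethyl)-3-hydroxy-1-methyl-3-(propan-2-yl)cyclopentane-1-carbaldehyde | CC(C)[C@]1(O)CC[C@](C)(C=O)[C@H]1C(OCC)OCC | intermediate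
19 | (3E)-4-[(1R,2R,3R)-2-(diethoxymethyl)-3-hydroxy-1-methyl-3-(propan-2-yl)cyclopentyl]but-3-en-2-one | CC(C)[C@]1(O)CC[C@](C)(/C=C/C(C)=O)[C@H]1C(OCC)OCC | intermediate
20 | (1R,2R,3R)-2-(diethoxymethyl)-3-methyl-3-[(1E)-3-methylbuta-1,3-dien-1-yl]-1-(propan-2-yl)cyclopentan-1-ol | CC(C)[C@]1(O)CC[C@](C)(/C=C/C(C)=C)[C@H]1C(OCC)OCC | intermediate
21 | 1-(ethoxy{(1R,2R,5R)-2-methyl-2-[(1E)-3-methylbuta-1,3-dien-1-yl]-5-(propan-2-yl)-5-[(triethylsilyl)oxy]cyclopentyl}methyl)-2,6-dimethylpyridinium triflate (C6 epimers) | CC(C)[C@]1(O[Si](CC)(CC)CC)CC[C@](C)(/C=C/C(C)=C)[C@H]1C(OCC)[n+]1c(C)cccc1C.[O-]S(=O)(=O)C(F)(F)F | intermediate (not isolated)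
22 | (1R,2R,5R)-2-methyl-2-[(1E)-3-methylbuta-1,3-dien-1-yl]-5-(propan-2-yl)-5-[(triethylsilyl)oxy]cyclopentane-1-carbaldehyde | CC(C)[C@]1(O[Si](CC)(CC)CC)CC[C@](C)(/C=C/C(C)=C)[C@H]1C=O | intermediate
23 | (3R,3aR,8aR)-6,8a-dimethyl-3-(propan-2-yl)-3-[(triethylsilyl)oxy]-2,3,3a,5,8,8a-hexahydroazulen-4(1H)-one | CC(C)[C@]1(O[Si](CC)(CC)CC)CC[C@]2(C)CC=C(C)CC(=O)[C@H]21 | intermediate
24 | (3R,3aS,4R,8aR)-6,8a-dimethyl-3-(propan-2-yl)-3-[(triethylsilyl)oxy]-1,2,3,3a,4,5,8,8a-octahydroazulen-4-ol | CC(C)[C@]1(O[Si](CC)(CC)CC)CC[C@]2(C)CC=C(C)C[C@@H](O)[C@H]21 | intermediate (not isolated)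
25 | (3R,3aS,4R,8aR)-6,8a-dimethyl-3-(propan-2-yl)-1,2,3,3a,4,5,8,8a-octahydroazulene-3,4-diol | CC(C)[C@]1(O)CC[C@]2(C)CC=C(C)C[C@@H](O)[C@H]21 | intermediate
26 | 4-hydroxybenzoic acid | OC(=O)c1ccc(O)cc1 | starting material
27 | tert-butyldimethylsilyl 4-{[tert-butyl(dimethyl)silyl]oxy}benzoate | CC(C)(C)[Si](C)(C)OC(=O)c1ccc(O[Si](C)(C)C(C)(C)C)cc1 | intermediate (not isolated)
28 | 4-{[tert-butyl(dimethyl)silyl]oxy}benzoic acid | CC(C)(C)[Si](C)(C)Oc1ccc(cc1)C(=O)O | intermediate
29 | (3R,3aS,4R,8aR)-3-hydroxy-6,8a-dimethyl-3-(propan-2-yl)-1,2,3,3a,4,5,8,8a-octahydroazulen-4-yl 4-{[tert-butyl(dimethyl)silyl]oxy}benzoate | CC(C)[C@]1(O)CC[C@]2(C)CC=C(C)C[C@@H](OC(=O)c3ccc(O[Si](C)(C)C(C)(C)C)cc3)[C@H]21 | intermediate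
30 | (8R,9S)-8,9-epoxide of 29, oxirane oxygen trans to the C1 methyl | CC(C)[C@]1(O)CC[C@]2(C)C[C@@H]3O[C@]3(C)C[C@@H](OC(=O)c3ccc(O[Si](C)(C)C(C)(C)C)cc3)[C@H]21 | intermediate
31 | CNP0163817.3, (1R,4R,5S,6R,8R,9S) in the skeleton numbering | CC(C)[C@]1(O)CC[C@]2(C)C[C@@H]3O[C@]3(C)C[C@@H](OC(=O)c3ccc(O)cc3)[C@H]21 | target

**Step count**

Total steps: 22. Longest linear sequence: 21 (steps 1–18 and 20–22; step 19 is a one-step side branch).

**Steps most likely to fail**

Step 9 (gold rearrangement). The pivalate may shift 1,3 to give an allenyl ester, the acetal may ionise under the Lewis-acidic conditions, or the cation may racemise before ring closure. The fallback sets out from 6 and comes back at 14; it keeps the rearrangement but moves the introduction of C6 to after ring formation. Ethynylmagnesium bromide adds to 6 to give the racemic ethynyl carbinol F1, MnO2 gives the ethynyl ketone F2, and reduction with (S)-Me-CBS/BH3·SMe2 gives the (S)-alcohol F3 (here the ethynyl group is clearly the small substituent). Pivaloylation gives the terminal-alkyne pivalate F4, the parent substrate class of this rearrangement with no acetal present. Ph3PAuCl/AgSbF6 in wet MeCN should give, through the dienyl pivalate F5, the (R)-cyclopentenone F6. Me3SiOTf/Et3N then forms the cross-conjugated silyl dienol ether F7 (C5 is the only enolisable position), and HC(OEt)3 with BF3·OEt2 (Mukaiyama-type reaction) places the diethoxymethyl group on C5 to give 14, whose C5 is equilibrated in step 10 as before.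

Step 17 (hydroacylation). The hindered acyl rhodium hydride may lose CO, or reductive elimination may occur at C9 to give a cyclopentanone instead of the seven-membered ring. The fallback sets out from 18 and comes back at 23, closing the ring by olefin metathesis at C8=C9. Vinylmagnesium bromide adds to the C10 aldehyde of 18 to give the allylic alcohol F8 (C10 epimers), and methyl chloroformate/pyridine converts the secondary hydroxyl into the carbonate F9. Pd(OAc)2/n-Bu3P with HCO2NH4 (zerovalent palladium, formate reduction of the π-allyl complex with hydride delivered to the substituted terminus) gives the allyl compound F10. TESOTf/2,6-lutidine then water gives, through the lutidinium salt F11, the silyl ether aldehyde F12. 2-Methylallylmagnesium chloride adds to give the homoallylic alcohol F13 (C6 epimers), and the second-generation Grubbs catalyst (H2IMes)(PCy3)Cl2Ru=CHPh closes the ring to the cycloheptenol F14. Dess–Martin oxidation of F14 gives 23.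

Step 11 (isopropyl addition). The β-keto acetal may be enolised with loss of ethoxide, or the branched Grignard reagent may reduce the ketone by β-hydride transfer instead of adding. The fallback sets out from 15 and comes back at 16. Isopropenylmagnesium bromide with CeCl3, an sp2 nucleophile that has no β-hydrogen and is less hindered, adds with the same facial preference to give the isopropenyl carbinol F15. Homogeneous hydrogenation with [RhCl(PPh3)3]/H2, which does not cleave the allylic C–O bond, then gives 16.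

**Further compounds**

F1 | step 9 | racemic (E)-6-{[tert-butyl(dimethyl)silyl]oxy}-5-methylhex-4-en-1-yn-3-ol | C#CC(O)/C=C(\C)CO[Si](C)(C)C(C)(C)C
F2 | step 9 | (E)-6-{[tert-butyl(dimethyl)silyl]oxy}-5-methylhex-4-en-1-yn-3-one | C#CC(=O)/C=C(\C)CO[Si](C)(C)C(C)(C)C
F3 | step 9 | (3S,4E)-6-{[tert-butyl(dimethyl)silyl]oxy}-5-methylhex-4-en-1-yn-3-ol | C#C[C@@H](O)/C=C(\C)CO[Si](C)(C)C(C)(C)C
F4 | step 9 | (3S,4E)-6-{[tert-butyl(dimethyl)silyl]oxy}-5-methylhex-4-en-1-yn-3-yl 2,2-dimethylpropanoate | C#C[C@@H](OC(=O)C(C)(C)C)/C=C(\C)CO[Si](C)(C)C(C)(C)C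
F5 | step 9 | (3S)-3-({[tert-butyl(dimethyl)silyl]oxy}methyl)-3-methylcyclopenta-1,4-dien-1-yl 2,2-dimethylpropanoate (not isolated) | CC(C)(C)C(=O)OC1=C[C@@](C)(CO[Si](C)(C)C(C)(C)C)C=C1
F6 | step 9 | (4R)-4-({[tert-butyl(dimethyl)silyl]oxy}methyl)-4-methylcyclopent-2-en-1-one | O=C1C=C[C@](C)(CO[Si](C)(C)C(C)(C)C)C1
F7 | step 9 | tert-butyl(dimethyl){[(1S)-1-methyl-4-(trimethylsilyloxy)cyclopenta-2,4-dien-1-yl]methoxy}silane | C[Si](C)(C)OC1=C[C@@](C)(CO[Si](C)(C)C(C)(C)C)C=C1
F8 | step 17 | 16-type cyclopentanol with 1-hydroxyprop-2-en-1-yl on C1 (C10 epimers), C6 diethyl acetal, free C4–OH | CC(C)[C@]1(O)CC[C@](C)(C(O)C=C)[C@H]1C(OCC)OCC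
F9 | step 17 | methyl carbonate of F8 at the secondary hydroxyl | CC(C)[C@]1(O)CC[C@](C)(C(OC(=O)OC)C=C)[C@H]1C(OCC)OCC
F10 | step 17 | (1R,2R,3R)-2-(diethoxymethyl)-3-methyl-1-(propan-2-yl)-3-(prop-2-en-1-yl)cyclopentan-1-ol | CC(C)[C@]1(O)CC[C@](C)(CC=C)[C@H]1C(OCC)OCC
F11 | step 17 | 2,6-dimethylpyridinium triflate adduct from F10, C4–OTES (not isolated) | CC(C)[C@]1(O[Si](CC)(CC)CC)CC[C@](C)(CC=C)[C@H]1C(OCC)[n+]1c(C)cccc1C.[O-]S(=O)(=O)C(F)(F)F
F12 | step 17 | 2-methyl-5-(propan-2-yl)-2-(prop-2-en-1-yl)-5-[(triethylsilyl)oxy]cyclopentane-1-carbaldehyde (stereochemistry as in 22) | CC(C)[C@]1(O[Si](CC)(CC)CC)CC[C@](C)(CC=C)[C@H]1C=O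
F13 | step 17 | 2-methylallyl adduct of F12 at C6 (C6 epimers) | CC(C)[C@]1(O[Si](CC)(CC)CC)CC[C@](C)(CC=C)[C@H]1C(O)CC(C)=C
F14 | step 17 | 6,8a-dimethyl-3-(propan-2-yl)-3-[(triethylsilyl)oxy]-1,2,3,3a,4,5,8,8a-octahydroazulen-4-ol (C6 epimers) | CC(C)[C@]1(O[Si](CC)(CC)CC)CC[C@]2(C)CC=C(C)CC(O)[C@H]21
F15 | step 11 | 3-({[tert-butyl(dimethyl)silyl]oxy}methyl)-2-(diethoxymethyl)-3-methyl-1-(prop-1-en-2-yl)cyclopentan-1-ol (stereochemistry as in 16) | CC(=C)[C@]1(O)CC[C@](C)(CO[Si](C)(C)C(C)(C)C)[C@H]1C(OCC)OCC
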